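## Retrosynthetic overview

1. Locants (target): C1 = CH–OMe, C2 = bridgehead CH, C3 = CH2, C4 = CH–iPr, C5 = quaternary bridgehead, C6/C7 = CH2CH2, C8 = C–CH3, C9/C10 = ring-fusion CH, C11 = C(OH)CH3, C12 = CH–OH, C13 = CH2, C14 = CH–Br, C15 = bridge CH2; norbornane = C1, C2, C3, C4, C5, C10, C15; ring C = C5 to C10; ring D = C8, C9, C11, C12, C13, C14.
2. Enabling feature: in ring D the bonds C9–C11 and C8–C14 flank the trans ring-fusion bond C8–C9 (quaternary C8–CH3; C7 and C10 trans). This is the retron of an intermolecular Diels–Alder reaction between a C11–C14 1-oxydiene and an (E)-enone C7(=O)–C8(CH3)=C9.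
3. The same cycloaddition turns C8=C9 into a single bond, so the tether C6–C7–C8–C9 can fold for the first time. An intramolecular Diels–Alder reaction of a 2-isopropylcyclopentadiene (C2, C3, C4, C5, C15) onto the alkenylboronate C10=C1 then closes ring C and the norbornene (bonds C5–C10 and C1–C2). The diene is carried latent as a tertiary allylic silyl ether and released in the same flask.
4. After the cascade only adjustments remain: C1–B to C1–OMe, C7=O to CH2, exo hydrogenation of C3=C4, and in ring D C14–O to ketone, dienyl triflate, vinyl bromide, radical hydrogenation (equatorial Br), then C11=C12 epoxide to the trans-diaxial diol.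
5. Ring order: cyclopentene (step 1), then ring D, ring C and the norbornene (all in step 6); the acyclic precursor comes from a phosphonate dianion addition and an olefination.

Key step: step 6

Remark: 1, 2, 4, 6 and 9 are taken as catalogue compounds; 5, 7 and 8 are racemic at the carbinol carbon, which is erased in step 6.
Remark: the C11 and C14 centres created in step 6 are made planar later; structures 11 to 19 show the expected endo adduct.

## Route

Step 1
Reactants: 1 3-methylbut-1-yne; 2 ethylene
Product: 3 2-isopropylcyclopent-2-en-1-one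
Conditions: Co2(CO)8 (5 mol %), CO (20 bar), ethylene (40 bar), PhMe, 120 °C
Reagents that add atoms: carbon monoxide, [C-]#[O+]
Why: Catalytic intermolecular Pauson–Khand reaction, in which a terminal alkyne places its substituent next to the carbonyl and ethylene leaves no alkene regiochemistry to control.

Step 2
Reactants: 3 2-isopropylcyclopent-2-en-1-one; 4 diethyl (3-oxobutan-2-yl)phosphonate
Product: 5 diethyl [4-(1-hydroxy-2-isopropylcyclopent-2-en-1-yl)-3-oxobutan-2-yl]phosphonate (racemic, diastereomer mixture)
Conditions: 4, NaH, THF, 0 °C; n-BuLi, −78 °C; then 3, −78 °C; aq. NH4Cl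
Reagents that add atoms: none
Why: Dianion aldol addition of a β-ketophosphonate, whose terminal (γ) carbanion should add 1,2 to the enone carbonyl; the new carbinol centre is racemic and is destroyed in step 6.

Step 3
Reactants: 5 hydroxy β-ketophosphonate; 6 (E)-3-(4,4,5,5-tetramethyl-1,3,2-dioxaborolan-2-yl)prop-2-enal
Product: 7 (3E,5E)-1-(1-hydroxy-2-isopropylcyclopent-2-en-1-yl)-3-methyl-6-(4,4,5,5-tetramethyl-1,3,2-dioxaborolan-2-yl)hexa-3,5-dien-2-one
Conditions: LiCl, iPr2NEt, MeCN, rt
Reagents that add atoms: none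
Why: Horner–Wadsworth–Emmons olefination under Masamune–Roush conditions, which should give the thermodynamically preferred (E)-trisubstituted enone (C7 trans to C10) and keep the (E)-alkenylboronate of 6 intact.

Step 4
Reactants: 7 dienone carbinol
Product: 8 triethylsilyl ether of 7
Conditions: Et3SiOTf, 2,6-lutidine, CH2Cl2, −78 °C
Reagents that add atoms: triethylsilyl trifluoromethanesulfonate, CC[Si](CC)(CC)OS(=O)(=O)C(F)(F)F
Why: Silyl triflate silylation of the tertiary alcohol, so that the latent cyclopentadiene meets the Lewis acid of step 6 neither as a free hydroxyl nor as a free diene.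

Step 5
Reactants: 9 (E)-pent-2-enal
Product: 10 (1E,3E)-1-(triisopropylsilyloxy)penta-1,3-diene
Conditions: iPr3SiOTf, Et3N, Et2O, 0 °C to rt
Reagents that add atoms: triisopropylsilyl trifluoromethanesulfonate, CC(C)[Si](C(C)C)(C(C)C)OS(=O)(=O)C(F)(F)F
Why: Silyl dienol ether formation (O-silylation, then γ-deprotonation of the enal), which should give the (1E,3E)-diene as the favoured isomer.

Step 6
Reactants: 8 triethylsilyl ether of the dienone carbinol; 10 (1E,3E)-1-(triisopropylsilyloxy)penta-1,3-diene
Product: 13 tetracyclic keto boronate (norbornene C3=C4 fused to ring C ketone and ring D cyclohexene; endo C1–B(pin); C14–OSi(iPr)3), via cycloadduct 11 (not isolated), via cyclopentadiene 12 (not isolated)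
Conditions: 10 (3 equiv), (S)-3,3-diphenyl-1-(2-methylphenyl)tetrahydro-1H,3H-pyrrolo[1,2-c][1,3,2]oxazaborole·HN(SO2CF3)2 (20 mol %), CH2Cl2, −78 to −40 °C; then pyridine (0.25 equiv), solvent switch to PhMe, pyridinium p-toluenesulfonate (0.3 equiv), 110 °C
Reagents that add atoms: none
Why: The oxazaborolidinium-bound (E)-enone of 8 and 1-silyloxydiene 10 combine in an asynchronous intermolecular [4+2] cycloaddition (closest known type: oxazaborolidinium-catalysed Diels–Alder reactions of enones with silyloxydienes), the methyl-bearing nucleophilic diene terminus bonding to the β-carbon C9 and the oxygenated terminus to the α-carbon C8, which closes ring D. The catalyst-shielded enone face fixes C8 and C9 in the absolute sense (the catalyst enantiomer is chosen by the usual pre-transition-state model, the antipode being used if the sense proves opposite), and the (E)-geometry fixes their trans relation, whereas C11 and C14 are erased later. Warm pyridinium tosylate then ionises the tertiary allylic silyl ether, E1 loss of Et3SiOH gives cyclopentadienes that equilibrate by [1,5]-hydrogen shifts, and both carbinol epimers and all diene isomers drain through 12, the only isomer with the tether on a diene terminus. Because C8–C9 is now an sp3–sp3 bond, the four-atom tether C6–C7–C8–C9 can fold, and a type 1 intramolecular Diels–Alder reaction of the 1-substituted cyclopentadiene closes ring C as the six-membered tether ring and the norbornene by the bonds C5–C10 and C1–C2. Substrate control from C8 and C9 sets C10 and C5 (trans-diequatorial tether on ring D, chair-like exo-fused ring C, alkene reacting in its A(1,3)-minimised rotamer so that C1 avoids the axial C8 methyl group), the (E)-alkenylboronate places boron endo at C1 trans to C9, and C2 follows from suprafacial addition. The step needs chemoselectivity (no cyclopentadiene exists while the Lewis acid is active), site selectivity for the α,β- over the boron-bearing γ,δ-alkene (largest LUMO coefficient at C9, bulky boronate terminus) and enantioface control by the catalyst.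

Step 7
Reactants: 13 tetracyclic keto boronate
Product: 14 endo C1 alcohol
Conditions: 30% H2O2, 2 M NaOH, THF, 0 °C
Reagents that add atoms: hydrogen peroxide, OO
Why: Oxidation of a secondary alkylboronate by 1,2-migration from boron to oxygen, which proceeds with retention and so should transfer the endo configuration at C1 to the alcohol.

Step 8
Reactants: 14 endo C1 alcohol
Product: 15 C1 methyl ether (C7 ketone)
Conditions: MeOTf, 2,6-di-tert-butyl-4-methylpyridine, CH2Cl2, rt
Reagents that add atoms: methyl trifluoromethanesulfonate, COS(=O)(=O)C(F)(F)F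
Why: O-Alkylation of the alcohol with methyl triflate under non-basic conditions, which should leave the enolisable C7 ketone and the silyl ether untouched and affects no stereocentre.

Step 9
Reactants: 15 C1 methyl ether (C7 ketone)
Product: 17 C7-deoxygenated tetracycle (C3=C4 and C12=C13 retained), via hydrazone 16 (not isolated)
Conditions: N2H4·H2O, diethylene glycol, 130 °C; then KOH, 195 °C
Reagents that add atoms: none
Why: Wolff–Kishner reduction in the Huang–Minlon mode; forming the hydrazone before the base is added protects the β-silyloxy ketone from retro-aldol cleavage, and the ethers and alkenes should tolerate the base.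

Step 10
Reactants: 17 C7-deoxygenated tetracycle
Product: 18 norbornane with endo isopropyl at C4
Conditions: 2-nitrobenzenesulfonylhydrazide, Et3N, CH2Cl2, rt
Reagents that add atoms: none
Why: Diimide reduction, which is far faster for the strained norbornene alkene than for the hindered ring D alkene; delivery of both hydrogens from the exo face should place the isopropyl group endo at C4.

Step 11
Reactants: 18 norbornane silyl ether
Product: 19 allylic alcohol (C14–OH)
Conditions: Bu4NF, THF, 50 °C
Reagents that add atoms: none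
Why: Fluoride-mediated cleavage of the silyl ether; no stereocentre is touched.

Step 12
Reactants: 19 allylic alcohol
Product: 20 enone (C14=O, C12=C13)
Conditions: Dess–Martin periodinane, CH2Cl2, rt
Reagents that add atoms: none
Why: Dess–Martin oxidation of the hindered allylic alcohol, which removes the C14 stereocentre.

Step 13
Reactants: 20 enone
Product: 21 dienyl triflate (C11=C12, C13=C14–OTf)
Conditions: KN(SiMe3)2, THF, −78 °C; PhNTf2, −78 to 0 °C
Reagents that add atoms: N-phenylbis(trifluoromethanesulfonimide), O=S(=O)(N(c1ccccc1)S(=O)(=O)C(F)(F)F)C(F)(F)F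
Why: Extended enolate formation and O-triflation: C8 is quaternary, so the base can only remove the γ-hydrogen at C11, and trapping on oxygen gives the 2-triflyloxy-1,3-diene with the alkene moved to C11=C12 and the C11 centre erased.

Step 14
Reactants: 21 dienyl triflate
Product: 22 bromodiene (C11=C12, C13=C14–Br)
Conditions: Ni(cod)2 (10 mol %, zerovalent nickel), LiBr, DMA/THF, rt
Reagents that add atoms: lithium bromide, [Li+].[Br-]
Why: Nickel-catalysed triflate-to-halide exchange of an enol triflate (oxidative addition, halide exchange, reductive elimination), which keeps the alkene position.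

Step 15
Reactants: 22 bromodiene
Product: 23 vinyl epoxide (C11–C12 oxirane on the face of C9–H; C13=C14–Br)
Conditions: mCPBA, CH2Cl2, −20 to 0 °C
Reagents that add atoms: 3-chloroperoxybenzoic acid, OOC(=O)c1cccc(Cl)c1
Why: Prilezhaev epoxidation of the more electron-rich, bromine-free trisubstituted alkene; the peracid should approach anti to the axial C8 methyl group, which sets C11 and C12.

Step 16
Reactants: 23 vinyl epoxide
Product: 24 epoxy bromide (C14–Br equatorial)
Conditions: Mn(dpm)3 (10 mol %; dpm = dipivaloylmethanato), PhSiH3, tBuOOH, iPrOH, rt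
Reagents that add atoms: none
Why: Metal-hydride hydrogen-atom-transfer hydrogenation (Mukaiyama type): the hydrogen atom should add to C13 to give the tertiary α-bromo radical at C14, which takes its second hydrogen axially, anti to the adjacent axial C8 methyl group, leaving bromine equatorial and the C–Br bond and oxirane intact.

Step 17
Reactants: 24 epoxy bromide
Product: 25 CNP0130529.1 (target)
Conditions: 5% aq. HClO4, THF, 0 °C to rt
Reagents that add atoms: water, O
Why: Acid-catalysed epoxide hydrolysis under Fürst–Plattner control: water should attack the tertiary C11 with inversion, on the face of the C8 methyl group, giving the trans-diaxial diol with retention at C12.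

## Compound list

1 | 3-methylbut-1-yne | CC(C)C#C | starting material
2 | ethylene | C=C | starting material
3 | 2-isopropylcyclopent-2-en-1-one | CC(C)C1=CCCC1=O | intermediate
4 | diethyl (3-oxobutan-2-yl)phosphonate | CCOP(=O)(OCC)C(C)C(C)=O | starting material
5 | diethyl [4-(1-hydroxy-2-isopropylcyclopent-2-en-1-yl)-3-oxobutan-2-yl]phosphonate (racemic) | CCOP(=O)(OCC)C(C)C(=O)CC1(O)CCC=C1C(C)C | intermediate
6 | (E)-3-(4,4,5,5-tetramethyl-1,3,2-dioxaborolan-2-yl)prop-2-enal | O=C/C=C/B1OC(C)(C)C(C)(C)O1 | starting material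
7 | (3E,5E)-1-(1-hydroxy-2-isopropylcyclopent-2-en-1-yl)-3-methyl-6-(pinacolboryl)hexa-3,5-dien-2-one (racemic) | CC(C)C1=CCCC1(O)CC(=O)/C(C)=C/C=C/B2OC(C)(C)C(C)(C)O2 | intermediate
8 | triethylsilyl ether of 7 (racemic) | CC(C)C1=CCCC1(O[Si](CC)(CC)CC)CC(=O)/C(C)=C/C=C/B2OC(C)(C)C(C)(C)O2 | intermediate
9 | (E)-pent-2-enal | CC/C=C/C=O | starting material
10 | (1E,3E)-1-(triisopropylsilyloxy)penta-1,3-diene | C/C=C/C=C/O[Si](C(C)C)(C(C)C)C(C)C | intermediate
11 | ring D cycloadduct: cyclohexene with C8 (CH3 and the acyl chain to the silyloxycyclopentenyl unit) trans to C9 ((E)-2-borylvinyl); C11–CH3 and C14–OSi(iPr)3 cis to the acyl group; both carbinol epimers | CC(C)C1=CCCC1(O[Si](CC)(CC)CC)CC(=O)[C@@]4(C)[C@H](/C=C/B5OC(C)(C)C(C)(C)O5)[C@@H](C)C=C[C@H]4O[Si](C(C)C)(C(C)C)C(C)C | intermediate (not isolated)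
12 | cyclopentadiene: same ring D unit, acyl chain ending in 2-isopropylcyclopenta-1,3-dien-1-ylmethyl | CC(C)C1=C(CC(=O)[C@@]4(C)[C@H](/C=C/B5OC(C)(C)C(C)(C)O5)[C@@H](C)C=C[C@H]4O[Si](C(C)C)(C(C)C)C(C)C)CC=C1 | intermediate (not isolated)
13 | tetracyclic keto boronate: C1–B(pin) endo, C9 exo on C10, C3=C4 (iPr on C4), C7=O, C8–CH3 trans to C9–H, C12=C13, C11–CH3 and C14–OSi(iPr)3 on the face of C7 | CC5(C)OB(OC5(C)C)[C@H]1[C@H]2C=C(C(C)C)[C@]3(CC(=O)[C@@]4(C)[C@H]([C@H]13)[C@@H](C)C=C[C@H]4O[Si](C(C)C)(C(C)C)C(C)C)C2 | intermediate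
14 | endo C1 alcohol of 13 | O[C@H]1[C@H]2C=C(C(C)C)[C@]3(CC(=O)[C@@]4(C)[C@H]([C@H]13)[C@@H](C)C=C[C@H]4O[Si](C(C)C)(C(C)C)C(C)C)C2 | intermediate
15 | C1 methyl ether (C7 ketone) | CO[C@H]1[C@H]2C=C(C(C)C)[C@]3(CC(=O)[C@@]4(C)[C@H]([C@H]13)[C@@H](C)C=C[C@H]4O[Si](C(C)C)(C(C)C)C(C)C)C2 | intermediate
16 | C7 hydrazone of 15 | CO[C@H]1[C@H]2C=C(C(C)C)[C@]3(CC(=NN)[C@@]4(C)[C@H]([C@H]13)[C@@H](C)C=C[C@H]4O[Si](C(C)C)(C(C)C)C(C)C)C2 | intermediate (not isolated)
17 | C7-deoxygenated tetracycle (C3=C4, C12=C13) | CO[C@H]1[C@H]2C=C(C(C)C)[C@]3(CC[C@@]4(C)[C@H]([C@H]13)[C@@H](C)C=C[C@H]4O[Si](C(C)C)(C(C)C)C(C)C)C2 | intermediate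
18 | norbornane with endo isopropyl at C4 (C12=C13, C14–OSi(iPr)3) | CO[C@H]1[C@H]2C[C@@H](C(C)C)[C@]3(CC[C@@]4(C)[C@H]([C@H]13)[C@@H](C)C=C[C@H]4O[Si](C(C)C)(C(C)C)C(C)C)C2 | intermediate
19 | allylic alcohol (C14–OH axial, C12=C13) | CO[C@H]1[C@H]2C[C@@H](C(C)C)[C@]3(CC[C@@]4(C)[C@H]([C@H]13)[C@@H](C)C=C[C@H]4O)C2 | intermediate
20 | enone (C14=O, C12=C13) | CO[C@H]1[C@H]2C[C@@H](C(C)C)[C@]3(CC[C@@]4(C)[C@H]([C@H]13)[C@@H](C)C=CC4=O)C2 | intermediate
21 | dienyl triflate (C11=C12, C13=C14–OTf) | CO[C@H]1[C@H]2C[C@@H](C(C)C)[C@]3(CC[C@@]4(C)[C@H]([C@H]13)C(C)=CC=C4OS(=O)(=O)C(F)(F)F)C2 | intermediate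
22 | bromodiene (C11=C12, C13=C14–Br) | CO[C@H]1[C@H]2C[C@@H](C(C)C)[C@]3(CC[C@@]4(C)[C@H]([C@H]13)C(C)=CC=C4Br)C2 | intermediate
23 | vinyl epoxide (C11–C12 oxirane on the face of C9–H, C13=C14–Br) | CO[C@H]1[C@H]2C[C@@H](C(C)C)[C@]3(CC[C@@]4(C)[C@H]([C@H]13)[C@@]5(C)O[C@H]5C=C4Br)C2 | intermediate
24 | epoxy bromide (C14–Br equatorial) | CO[C@H]1[C@H]2C[C@@H](C(C)C)[C@]3(CC[C@@]4(C)[C@H]([C@H]13)[C@@]5(C)O[C@H]5C[C@@H]4Br)C2 | intermediate
25 | CNP0130529.1 | CO[C@H]1[C@H]2C[C@@H](C(C)C)[C@]3(CC[C@@]4(C)[C@H]([C@H]13)[C@](C)(O)[C@@H](O)C[C@@H]4Br)C2 | target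

## Step count and risks

Total steps: 17. Longest linear sequence: 16 (steps 1 to 4 and 6 to 17; step 5 is a one-step branch).

**Step 6.** The catalyst may discriminate the two enone faces poorly, because this α-methyl ketone offers no α-vinyl or formyl C–H contact to organise it on the oxazaborolidinium. The fallback sets out from 8 and swaps asymmetric catalysis for a racemic cascade plus resolution. The same one-pot sequence with an achiral Lewis acid (Me2AlCl, CH2Cl2, −78 °C; then pyridinium p-toluenesulfonate, PhMe, 110 °C) should give 11, 12 and 13 together with their mirror-image series: the enantiomeric cycloadduct F1 and the enantiomeric cyclopentadiene F2 in the flask, and the enantiomeric tetracycle F3. Oxidation as in step 7 gives 14 with its enantiomer F4. A lipase-mediated kinetic resolution (Burkholderia cepacia lipase, vinyl acetate, tBuOMe) is expected to acylate one antipode; written for the unwanted one, it gives the enantiomeric acetate F5, and chromatography returns enantiopure 14, where the route is rejoined.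

**Step 16.** Hydrogen-atom transfer may go to C14 first, after which the β-bromo radical loses bromine, or the second hydrogen may arrive on the wrong face. The fallback sets out from enone 20 and installs bromine by substitution instead. Kinetic protonation of the extended potassium enolate (KOtBu, tBuOH; then aq. AcOH) should give the β,γ-unsaturated ketone F6. LiBH(s-Bu)3 attacks equatorially to give the axial homoallylic alcohol F7. An Appel reaction (CBr4, PPh3) with inversion gives the equatorial bromide F8, and mCPBA epoxidation of its C11=C12 alkene, anti to the C8 methyl group, returns to the route at 24.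

**Step 14.** Oxidative addition of zerovalent nickel into a dienyl triflate flanked by a quaternary carbon may be slow, so that triflate cleavage or reduction competes. The fallback sets out from 21: palladium-catalysed stannylation (Pd(PPh3)4, LiCl, Me3SnSnMe3, dioxane, 80 °C) should give the dienylstannane F9, and bromodestannylation with N-bromosuccinimide returns to the route at 22.

## Further compounds

F1 | step 6 | enantiomer of cycloadduct 11 | CC(C)C1=CCCC1(O[Si](CC)(CC)CC)CC(=O)[C@]4(C)[C@@H](/C=C/B5OC(C)(C)C(C)(C)O5)[C@H](C)C=C[C@@H]4O[Si](C(C)C)(C(C)C)C(C)C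
F2 | step 6 | enantiomer of cyclopentadiene 12 | CC(C)C1=C(CC(=O)[C@]4(C)[C@@H](/C=C/B5OC(C)(C)C(C)(C)O5)[C@H](C)C=C[C@@H]4O[Si](C(C)C)(C(C)C)C(C)C)CC=C1
F3 | step 6 | enantiomer of tetracyclic keto boronate 13 | CC5(C)OB(OC5(C)C)[C@@H]1[C@@H]2C=C(C(C)C)[C@@]3(CC(=O)[C@]4(C)[C@@H]([C@@H]13)[C@H](C)C=C[C@@H]4O[Si](C(C)C)(C(C)C)C(C)C)C2
F4 | step 6 | enantiomer of alcohol 14 | O[C@@H]1[C@@H]2C=C(C(C)C)[C@@]3(CC(=O)[C@]4(C)[C@@H]([C@@H]13)[C@H](C)C=C[C@@H]4O[Si](C(C)C)(C(C)C)C(C)C)C2
F5 | step 6 | acetate of the enantiomer of alcohol 14 | CC(=O)O[C@@H]1[C@@H]2C=C(C(C)C)[C@@]3(CC(=O)[C@]4(C)[C@@H]([C@@H]13)[C@H](C)C=C[C@@H]4O[Si](C(C)C)(C(C)C)C(C)C)C2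
F6 | step 16 | β,γ-unsaturated ketone (C14=O, C11=C12) | CO[C@H]1[C@H]2C[C@@H](C(C)C)[C@]3(CC[C@@]4(C)[C@H]([C@H]13)C(C)=CCC4=O)C2
F7 | step 16 | axial homoallylic alcohol (C14–OH, C11=C12) | CO[C@H]1[C@H]2C[C@@H](C(C)C)[C@]3(CC[C@@]4(C)[C@H]([C@H]13)C(C)=CC[C@H]4O)C2
F8 | step 16 | equatorial homoallylic bromide (C14–Br, C11=C12) | CO[C@H]1[C@H]2C[C@@H](C(C)C)[C@]3(CC[C@@]4(C)[C@H]([C@H]13)C(C)=CC[C@@H]4Br)C2
F9 | step 14 | dienyl trimethylstannane (C11=C12, C13=C14–SnMe3) | CO[C@H]1[C@H]2C[C@@H](C(C)C)[C@]3(CC[C@@]4(C)[C@H]([C@H]13)C(C)=CC=C4[Sn](C)(C)C)C2
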